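**Strategy.** Ring A is a resorcinol with four adjacent substituents: the acyl carbon at C4a, O1 at C8a, the carbon chain at C8 and the hydroxyl at C7. The route rests on disconnecting C5–C6 and C4a–C8a, so that this contiguous pattern is assembled and not imposed on a preformed arene. A 1,1,3-trioxygenated 2-allyl diene, whose enol oxygen already bears the silyl group meant for O7, adds to a terminal ynone that holds C2–C4 and the benzylic oxygen stereocentre. Aromatisation then delivers ring A with the C8 handle locked between its two oxygens. Mitsunobu inversion closes ring C, and a silicon-tethered ring-closing metathesis installs the Z side chain.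

Key step: step 7

Remark: ring atoms carry flavanone numbers (O1, C2–C4, C4a, C5–C8, C8a); the double-bond geometries of 4 and 5 and the ketal configuration of 11 are not controlled and are erased in the next bond-forming event.

**Route**

Step 1
Reactants: 1 methyl acetoacetate; 2 allyl bromide
Product: 3 methyl 2-acetylpent-4-enoate (racemic)
Conditions: NaH, THF, 0 °C to rt, slight excess of 1
Reagents that add atoms: none
Why: C-alkylation of the sodium enolate of a β-keto ester with a reactive allylic bromide (acetoacetic ester alkylation), the excess of 1 limiting dialkylation.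

Step 2
Reactants: 3 methyl 2-acetylpent-4-enoate
Product: 4 methyl (Z)-2-allyl-3-(triisopropylsilyloxy)but-2-enoate
Conditions: TIPSOTf, Et3N, CH2Cl2, 0 °C
Reagents that add atoms: triisopropylsilyl trifluoromethanesulfonate, CC(C)[Si](OS(=O)(=O)C(F)(F)F)(C(C)C)C(C)C
Why: Soft enolisation at the doubly activated carbon and O-silylation give the conjugated silyl enol ether (silyl enol ether formation), and the bulky silyl group is placed here because this oxygen becomes O7 and keeps it as its protecting group.

Step 3
Reactants: 4 methyl (Z)-2-allyl-3-(triisopropylsilyloxy)but-2-enoate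
Product: 5 (1E)-2-allyl-1-methoxy-3-(triisopropylsilyloxy)-1-(trimethylsilyloxy)buta-1,3-diene
Conditions: LDA, THF, −78 °C; TMSCl, −78 °C to rt; non-aqueous work-up
Reagents that add atoms: chlorotrimethylsilane, C[Si](C)(C)Cl
Why: γ-Deprotonation of the β-silyloxy enoate and O-silylation of the dienolate at the ester oxygen is the standard second stage of 1,3-bis(silyloxy)diene synthesis (silyl ketene acetal formation).

Step 4
Reactants: 6 ethyl (R)-3-hydroxy-3-phenylpropanoate
Product: 7 ethyl (R)-3-(tert-butyldimethylsilyloxy)-3-phenylpropanoate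
Conditions: TBSCl, imidazole, DMF, rt
Reagents that add atoms: tert-butyldimethylsilyl chloride, CC(C)(C)[Si](C)(C)Cl
Why: Imidazole-mediated silylation of a secondary alcohol is near-neutral, so neither retro-aldol cleavage nor elimination should occur and the stereocentre is untouched.

Step 5
Reactants: 7 ethyl (R)-3-(tert-butyldimethylsilyloxy)-3-phenylpropanoate
Product: 8 (R)-3-(tert-butyldimethylsilyloxy)-N-methoxy-N-methyl-3-phenylpropanamide
Conditions: MeNHOMe·HCl, iPrMgCl, THF, −20 to 0 °C
Reagents that add atoms: N,O-dimethylhydroxylamine hydrochloride, CNOC.Cl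
Why: The chloromagnesium amide of N,O-dimethylhydroxylamine converts the ester directly into the Weinreb amide (Weinreb amidation) at a temperature low enough to keep the β-silyloxy group from eliminating.

Step 6
Reactants: 8 (R)-3-(tert-butyldimethylsilyloxy)-N-methoxy-N-methyl-3-phenylpropanamide; 9 ethynylmagnesium bromide
Product: 10 (R)-5-(tert-butyldimethylsilyloxy)-5-phenylpent-1-yn-3-one
Conditions: THF, 0 °C; inverse quench into cold aqueous NaHSO4
Reagents that add atoms: none
Why: Acetylide addition to a Weinreb amide stops at the chelated tetrahedral intermediate (Weinreb ketone synthesis), and the acidic inverse quench should prevent conjugate addition of the liberated hydroxylamine to the ynone.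

Step 7
Reactants: 5 (1E)-2-allyl-1-methoxy-3-(triisopropylsilyloxy)-1-(trimethylsilyloxy)buta-1,3-diene; 10 (R)-5-(tert-butyldimethylsilyloxy)-5-phenylpent-1-yn-3-one
Product: 12 (R)-1-[3-allyl-2-hydroxy-4-(triisopropylsilyloxy)phenyl]-3-(tert-butyldimethylsilyloxy)-3-phenylpropan-1-one, via cyclohexadiene cycloadduct 11 (not isolated)
Conditions: 5 (1.5 equiv), toluene, 20 to 70 °C; then 0.5 M HCl, THF, 0 °C
Reagents that add atoms: none
Why: The electron-rich diene adds to the electron-poor alkyne in a thermal [4+2] cycloaddition (Diels–Alder benzannulation of a 1,1-dioxygenated 3-silyloxydiene with an acetylenic ketone, possibly running as Mukaiyama–Michael addition followed by 6-exo-trig Claisen-type closure to the same ring): the diene CH2 terminus (future C6) bonds to the ynone β-carbon (C5) and the ketene acetal carbon (C8a) to the α-carbon (C4a). Ring A is closed by this intermolecular cycloaddition as cyclohexa-1,4-diene 11; collapse of the mixed methyl trimethylsilyl ketal at C8a, completed by the dilute acid work-up, gives a dienone that tautomerises to the phenol, so the C7 silyl enol ether becomes the aryl triisopropylsilyl ether without being cleaved. No stereocentre is formed and the benzylic silyloxy centre is remote from every bond change. The step needs regioselectivity, which follows from pairing the most nucleophilic diene terminus with the ynone β-carbon, and the allyl group on C8 blocks the alternative [3+3] mode through C8 and C6 because that carbon could not aromatise. It also needs chemoselectivity, which the absence of any Lewis acid should secure, since neither carbonyl 1,2-addition nor β-elimination of the tert-butyldimethylsilyloxy group is then triggered.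

Step 8
Reactants: 12 (R)-1-[3-allyl-2-hydroxy-4-(triisopropylsilyloxy)phenyl]-3-(tert-butyldimethylsilyloxy)-3-phenylpropan-1-one
Product: 13 (R)-1-[3-allyl-2-hydroxy-4-(triisopropylsilyloxy)phenyl]-3-hydroxy-3-phenylpropan-1-one
Conditions: CSA (0.2 equiv), MeOH/CH2Cl2 (1:1), 0 °C to rt
Reagents that add atoms: none
Why: Acid-catalysed methanolysis cleaves an alkyl tert-butyldimethylsilyl ether much faster than a hindered, electron-poor aryl triisopropylsilyl ether (selective silyl ether solvolysis), and the mild acid should not dehydrate the β-hydroxy ketone.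

Step 9
Reactants: 13 (R)-1-[3-allyl-2-hydroxy-4-(triisopropylsilyloxy)phenyl]-3-hydroxy-3-phenylpropan-1-one
Product: 14 (S)-8-allyl-2-phenyl-7-(triisopropylsilyloxy)chroman-4-one
Conditions: PPh3, DIAD, THF (0.02 M), 0 °C to rt
Reagents that add atoms: none
Why: Intramolecular Mitsunobu etherification, in which the chelated 2-hydroxyl displaces the oxyphosphonium-activated benzylic oxygen in a 6-exo-tet SN2 closure with inversion, turns the R carbinol into the 2S centre of ring C.

Step 10
Reactants: 14 (S)-8-allyl-2-phenyl-7-(triisopropylsilyloxy)chroman-4-one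
Product: 15 (S)-2-phenyl-8-[(E)-prop-1-enyl]-7-(triisopropylsilyloxy)chroman-4-one
Conditions: RuHCl(CO)(PPh3)3 (5 mol %), toluene, 80 °C
Reagents that add atoms: none
Why: Ruthenium hydride-catalysed olefin isomerisation (hydrometalation and β-hydride elimination) moves the terminal double bond into conjugation with ring A under neutral conditions that leave the silyl ether and the base-sensitive C2 centre alone.

Step 11
Reactants: 15 (S)-2-phenyl-8-[(E)-prop-1-enyl]-7-(triisopropylsilyloxy)chroman-4-one
Product: 16 (S)-7-hydroxy-2-phenyl-8-[(E)-prop-1-enyl]chroman-4-one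
Conditions: TBAF, AcOH (1:1), THF, 0 °C
Reagents that add atoms: none
Why: An aryl silyl ether para to a carbonyl group is cleaved rapidly by fluoride (fluoride desilylation), and the acetic acid buffer keeps the medium non-basic so that ring C should not open by retro-oxa-Michael reaction.

Step 12
Reactants: 17 (S)-2-methylglycidol
Product: 18 (R)-tert-butyldimethyl[(2-methyloxiran-2-yl)methoxy]silane
Conditions: TBSCl, imidazole, CH2Cl2, 0 °C to rt
Reagents that add atoms: tert-butyldimethylsilyl chloride, CC(C)(C)[Si](C)(C)Cl
Why: Routine silylation of a primary alcohol that does not involve the epoxide or its quaternary centre (the descriptor changes from S to R only because the substituent priorities change).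

Step 13
Reactants: 18 (R)-tert-butyldimethyl[(2-methyloxiran-2-yl)methoxy]silane
Product: 20 (R)-1-(tert-butyldimethylsilyloxy)-2-methylbut-3-en-2-ol, via sulfonium betaine 19 (not isolated)
Conditions: Me3S+ I− (3 equiv), n-BuLi (2.9 equiv), THF, −10 °C; then 18, −10 °C to rt
Reagents that add atoms: trimethylsulfonium iodide, C[S+](C)C.[I-]
Why: Dimethylsulfonium methylide opens the epoxide at its unsubstituted carbon and the betaine, deprotonated by excess ylide, eliminates dimethyl sulfide (one-carbon homologation of an epoxide to an allylic alcohol), the quaternary centre being untouched and therefore retained.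

Step 14
Reactants: 20 (R)-1-(tert-butyldimethylsilyloxy)-2-methylbut-3-en-2-ol
Product: 21 (R)-2-methylbut-3-ene-1,2-diol
Conditions: TBAF, THF, 0 °C to rt; direct chromatography
Reagents that add atoms: none
Why: Fluoride cleavage of a primary silyl ether runs in a non-acidic medium that cannot ionise the tertiary allylic alcohol.

Step 15
Reactants: 21 (R)-2-methylbut-3-ene-1,2-diol
Product: 22 (R)-2-hydroxy-2-methylbut-3-enyl acetate
Conditions: Ac2O (1.05 equiv), pyridine, CH2Cl2, 0 °C
Reagents that add atoms: acetic anhydride, CC(=O)OC(C)=O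
Why: Acetylation with anhydride and pyridine, without a nucleophilic catalyst, takes the primary hydroxyl and leaves the hindered tertiary one (chemoselective esterification).

Step 16
Reactants: 16 (S)-7-hydroxy-2-phenyl-8-[(E)-prop-1-enyl]chroman-4-one; 22 (R)-2-hydroxy-2-methylbut-3-enyl acetate
Product: 24 (2S)-7-{[(2R)-1-acetoxy-2-methylbut-3-en-2-yl]oxy(diphenyl)silyloxy}-2-phenyl-8-[(E)-prop-1-enyl]chroman-4-one, via chlorosilyl ether 23 (not isolated)
Conditions: 22 (1.3 equiv), Ph2SiCl2 (1.3 equiv), Et3N, DMAP (cat.), CH2Cl2, 0 °C to rt; then 16, imidazole, rt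
Reagents that add atoms: dichlorodiphenylsilane, Cl[Si](Cl)(c1ccccc1)c1ccccc1
Why: Stepwise substitution at silicon (temporary silicon tether formation): the tertiary alcohol should react only once with the dichlorosilane, as tertiary alcohols do in making tert-alkoxydiphenylsilyl chlorides, and the remaining Si–Cl bond then silylates the acidic 7-hydroxyl under mild amine base.

Step 17
Reactants: 24 the mixed diphenylsilaketal
Product: 25 cyclic diphenylsilaketal in which O7 and the tertiary oxygen are bridged by SiPh2 and a Z-alkene joins C8 to the R-configured quaternary carbon in an eight-membered ring fused to ring A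
Conditions: second-generation Hoveyda–Grubbs catalyst (10 mol %), toluene (0.002 M), 80 °C, argon purge
Reagents that add atoms: none
Why: Temporary silicon-tethered ring-closing metathesis, in which the catalyst loads on the vinyl group and closes the eight-membered dioxasilacycle onto the propenyl group with loss of propene, should give only the Z alkene because the ring cannot hold the E geometry.

Step 18
Reactants: 25 the cyclic diphenylsilaketal
Product: 26 (2S)-8-[(1Z,3R)-4-acetoxy-3-hydroxy-3-methylbut-1-enyl]-7-hydroxy-2-phenylchroman-4-one (target)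
Conditions: HF·pyridine, pyridine, THF, 0 °C to rt
Reagents that add atoms: none
Why: Fluoride cleaves both Si–O bonds of the silaketal (desilylation), and the pyridine buffer should protect the acetate, the Z allylic tertiary alcohol and ring C from acid- or base-induced side reactions.

**Compound list**

1 | methyl acetoacetate | COC(=O)CC(C)=O | starting material
2 | allyl bromide | C=CCBr | starting material
3 | methyl 2-acetylpent-4-enoate (racemic) | C=CCC(C(C)=O)C(=O)OC | intermediate
4 | methyl (Z)-2-allyl-3-(triisopropylsilyloxy)but-2-enoate | COC(=O)/C(CC=C)=C(/C)O[Si](C(C)C)(C(C)C)C(C)C | intermediate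
5 | (1E)-2-allyl-1-methoxy-3-(triisopropylsilyloxy)-1-(trimethylsilyloxy)buta-1,3-diene | C=C(O[Si](C(C)C)(C(C)C)C(C)C)/C(CC=C)=C(\OC)O[Si](C)(C)C | intermediate
6 | ethyl (R)-3-hydroxy-3-phenylpropanoate | CCOC(=O)C[C@@H](O)c1ccccc1 | starting material
7 | ethyl (R)-3-(tert-butyldimethylsilyloxy)-3-phenylpropanoate | CCOC(=O)C[C@@H](O[Si](C)(C)C(C)(C)C)c1ccccc1 | intermediate
8 | (R)-3-(tert-butyldimethylsilyloxy)-N-methoxy-N-methyl-3-phenylpropanamide | CON(C)C(=O)C[C@@H](O[Si](C)(C)C(C)(C)C)c1ccccc1 | intermediate
9 | ethynylmagnesium bromide | C#C[Mg]Br | starting material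
10 | (R)-5-(tert-butyldimethylsilyloxy)-5-phenylpent-1-yn-3-one | C#CC(=O)C[C@@H](O[Si](C)(C)C(C)(C)C)c1ccccc1 | intermediate
11 | (R)-1-[5-allyl-6-methoxy-4-(triisopropylsilyloxy)-6-(trimethylsilyloxy)cyclohexa-1,4-dienyl]-3-(tert-butyldimethylsilyloxy)-3-phenylpropan-1-one (both ketal epimers) | C=CCC1=C(O[Si](C(C)C)(C(C)C)C(C)C)CC=C(C(=O)C[C@@H](O[Si](C)(C)C(C)(C)C)c2ccccc2)C1(OC)O[Si](C)(C)C | intermediate (not isolated)
12 | (R)-1-[3-allyl-2-hydroxy-4-(triisopropylsilyloxy)phenyl]-3-(tert-butyldimethylsilyloxy)-3-phenylpropan-1-one | C=CCc1c(O[Si](C(C)C)(C(C)C)C(C)C)ccc(C(=O)C[C@@H](O[Si](C)(C)C(C)(C)C)c2ccccc2)c1O | intermediate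
13 | (R)-1-[3-allyl-2-hydroxy-4-(triisopropylsilyloxy)phenyl]-3-hydroxy-3-phenylpropan-1-one | C=CCc1c(O[Si](C(C)C)(C(C)C)C(C)C)ccc(C(=O)C[C@@H](O)c2ccccc2)c1O | intermediate
14 | (S)-8-allyl-2-phenyl-7-(triisopropylsilyloxy)chroman-4-one | C=CCc1c(O[Si](C(C)C)(C(C)C)C(C)C)ccc2c1O[C@H](c1ccccc1)CC2=O | intermediate
15 | (S)-2-phenyl-8-[(E)-prop-1-enyl]-7-(triisopropylsilyloxy)chroman-4-one | C/C=C/c1c(O[Si](C(C)C)(C(C)C)C(C)C)ccc2c1O[C@H](c1ccccc1)CC2=O | intermediate
16 | (S)-7-hydroxy-2-phenyl-8-[(E)-prop-1-enyl]chroman-4-one | C/C=C/c1c(O)ccc2c1O[C@H](c1ccccc1)CC2=O | intermediate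
17 | (S)-2-methylglycidol, (S)-(2-methyloxiran-2-yl)methanol | OC[C@]1(C)OC1 | starting material
18 | (R)-tert-butyldimethyl[(2-methyloxiran-2-yl)methoxy]silane | CC(C)(C)[Si](C)(C)OC[C@]1(C)OC1 | intermediate
19 | [(3R)-4-(tert-butyldimethylsilyloxy)-3-methyl-3-oxidobutyl]dimethylsulfonium (betaine) | C[S+](C)CC[C@@](C)([O-])CO[Si](C)(C)C(C)(C)C | intermediate (not isolated)
20 | (R)-1-(tert-butyldimethylsilyloxy)-2-methylbut-3-en-2-ol | CC(C)(C)[Si](C)(C)OC[C@](C)(O)C=C | intermediate
21 | (R)-2-methylbut-3-ene-1,2-diol | OC[C@](C)(O)C=C | intermediate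
22 | (R)-2-hydroxy-2-methylbut-3-enyl acetate | CC(=O)OC[C@](C)(O)C=C | intermediate
23 | (R)-2-[chloro(diphenyl)silyloxy]-2-methylbut-3-enyl acetate | CC(=O)OC[C@](C)(O[Si](Cl)(c1ccccc1)c1ccccc1)C=C | intermediate (not isolated)
24 | (2S)-7-{[(2R)-1-acetoxy-2-methylbut-3-en-2-yl]oxy(diphenyl)silyloxy}-2-phenyl-8-[(E)-prop-1-enyl]chroman-4-one | C/C=C/c1c(O[Si](c3ccccc3)(c3ccccc3)O[C@@](C)(COC(C)=O)C=C)ccc2c1O[C@H](c1ccccc1)CC2=O | intermediate
25 | cyclic diphenylsilaketal: O7 and the tertiary oxygen bridged by SiPh2, Z-alkene between C8 and the R quaternary carbon (CH3, CH2OAc) in an eight-membered ring fused to ring A, 2S | CC(=O)OC[C@@]1(C)/C=C\c2c(ccc3c2O[C@H](c2ccccc2)CC3=O)O[Si](c2ccccc2)(c2ccccc2)O1 | intermediate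
26 | (2S)-8-[(1Z,3R)-4-acetoxy-3-hydroxy-3-methylbut-1-enyl]-7-hydroxy-2-phenylchroman-4-one | CC(=O)OC[C@](C)(O)/C=C\c1c(O)ccc2c1O[C@H](c1ccccc1)CC2=O | target

**Count**

Total: 18 steps. Longest linear sequence: 11 steps (steps 4–11 and 16–18 from 6; the branch from 1 through steps 1–3, 7–11 and 16–18 is equally long).

**Steps most likely to fail**

Step 7. The terminal ynone may be consumed by oligomerisation or by addition at its carbonyl before the ring closes, the ketal may collapse incompletely, or the β-silyloxy group may eliminate. The fallback replaces the cycloaddition by acylation of an aryl anion; it sets out from Weinreb amide 8 and allyl bromide 2 and returns at 13. Commercial 1,3-bis(methoxymethoxy)benzene is lithiated between its two oxygens (n-BuLi, THF, 0 °C) and allylated with 2 to give 2-allyl-1,3-bis(methoxymethoxy)benzene F1. NBS in MeCN at 0 °C brominates the only activated position type, para to one ether and ortho to the other, to give 3-allyl-1-bromo-2,4-bis(methoxymethoxy)benzene F2. Bromine–lithium exchange (n-BuLi, THF, −78 °C) and addition of 8 give (R)-1-[3-allyl-2,4-bis(methoxymethoxy)phenyl]-3-(tert-butyldimethylsilyloxy)-3-phenylpropan-1-one F3. HCl in MeOH (0 °C to rt) removes both acetals and the silyl ether to give (R)-1-(3-allyl-2,4-dihydroxyphenyl)-3-hydroxy-3-phenylpropan-1-one F4. TIPSCl and imidazole then silylate only the non-chelated phenol para to the ketone, which gives 13.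

Step 17. The hindered propenyl group, flanked by two ortho oxygens, may engage the ruthenium alkylidene too slowly, so that intermolecular metathesis at the vinyl terminus or catalyst decay wins over closure of the eight-membered ring. The fallback forms the alkene without a tether and corrects its geometry afterwards; it sets out from 16 and 22 (step 16 is then skipped) and returns at 26. Cross-metathesis of 16 with an excess of 22 (second-generation Hoveyda–Grubbs catalyst, CH2Cl2, 40 °C) should give the E isomer (2S)-8-[(1E,3R)-4-acetoxy-3-hydroxy-3-methylbut-1-enyl]-7-hydroxy-2-phenylchroman-4-one F5. Triplet-sensitised contra-thermodynamic E-to-Z isomerisation of this styrenyl alkene (fac-Ir(ppy)3, blue LEDs, MeCN, rt) should then give 26.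

Step 9. The activated benzylic oxygen may eliminate to the chalcone, which would then close by unselective oxa-Michael addition and erode the configuration at C2. The fallback sets C2 by catalyst control on a chromone; it sets out from diene 5 and returns at 14. Diene 5 and commercial but-3-yn-2-one, under the conditions of step 7, should give 1-[3-allyl-2-hydroxy-4-(triisopropylsilyloxy)phenyl]ethanone F6. N,N-Dimethylformamide dimethyl acetal (toluene, 90 °C) converts it into (E)-1-[3-allyl-2-hydroxy-4-(triisopropylsilyloxy)phenyl]-3-(dimethylamino)prop-2-en-1-one F7. Brief treatment with HCl in CH2Cl2 closes this to 8-allyl-7-(triisopropylsilyloxy)chromen-4-one F8. Asymmetric 1,4-addition of phenylboronic acid (Hayashi–Miyaura reaction, [Rh(OH)(cod)]2 with a chiral bisphosphine of the enantiomeric series that delivers the 2S adduct, dioxane/H2O, no added base) then gives 14.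

**Further compounds**

F1 | step 7 | 2-allyl-1,3-bis(methoxymethoxy)benzene | C=CCc1c(OCOC)cccc1OCOC
F2 | step 7 | 3-allyl-1-bromo-2,4-bis(methoxymethoxy)benzene | C=CCc1c(OCOC)ccc(Br)c1OCOC
F3 | step 7 | (R)-1-[3-allyl-2,4-bis(methoxymethoxy)phenyl]-3-(tert-butyldimethylsilyloxy)-3-phenylpropan-1-one | C=CCc1c(OCOC)ccc(C(=O)C[C@@H](O[Si](C)(C)C(C)(C)C)c2ccccc2)c1OCOC
F4 | step 7 | (R)-1-(3-allyl-2,4-dihydroxyphenyl)-3-hydroxy-3-phenylpropan-1-one | C=CCc1c(O)ccc(C(=O)C[C@@H](O)c2ccccc2)c1O
F5 | step 17 | (2S)-8-[(1E,3R)-4-acetoxy-3-hydroxy-3-methylbut-1-enyl]-7-hydroxy-2-phenylchroman-4-one | CC(=O)OC[C@](C)(O)/C=C/c1c(O)ccc2c1O[C@H](c1ccccc1)CC2=O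
F6 | step 9 | 1-[3-allyl-2-hydroxy-4-(triisopropylsilyloxy)phenyl]ethanone | CC(=O)c1ccc(O[Si](C(C)C)(C(C)C)C(C)C)c(CC=C)c1O
F7 | step 9 | (E)-1-[3-allyl-2-hydroxy-4-(triisopropylsilyloxy)phenyl]-3-(dimethylamino)prop-2-en-1-one | CN(C)/C=C/C(=O)c1ccc(O[Si](C(C)C)(C(C)C)C(C)C)c(CC=C)c1O
F8 | step 9 | 8-allyl-7-(triisopropylsilyloxy)chromen-4-one | C=CCc1c(O[Si](C(C)C)(C(C)C)C(C)C)ccc2c1OC=CC2=O
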